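The route rests on cutting O1–C2 and C3–C4 of the upper pyran (C ring). Both bonds, the ring and the three upper stereocentres are made at once by a hetero-Diels–Alder reaction between an ortho-quinone methide of the resorcinol A ring and an (E)-styrylboronate whose boron is a masked C3 hydroxyl. The step exploits the all-equatorial C2-aryl/C3-oxy/C4-aryl array on O1–C2–C3–C4, with C4 bonded to C6′ of the gallocatechin D ring: this is the endo adduct of an E-methide and an E-alkene. The precursor is a diaryl carbinol linking a 4-benzyloxy-2-hydroxyphenyl ring to C6 of 8-bromo-hexa-O-benzylgallocatechin.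

Key step: step 7

Remarks and assumptions on the chemistry
- The target SMILES was checked: the upper unit is 2,3-trans-3,4-trans (2R,3S,4S; 2α-aryl, 3β-OH, 4α-aryl) and the lower unit is (2R,3S)-gallocatechin. All structures used are consistent with this and none needed correction. Primes denote the lower unit.
- The A ring is brought in as a commercial salicylaldehyde (as its phenolate) that is attacked by a C6-metalated gallocatechin. An ortho-silyloxy aryllithium would be open to O→C silyl migration, and this choice needs no phenol protecting group.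
- The enantiomer of TRIP that gives the required facial sense is used in step 7. A two-run screen under the same conditions shows which it is; the two possible all-trans adducts are diastereomers and should be separable.

Step 1
Reactants: 1 (+)-gallocatechin
Product: 2 5,7,3′,4′,5′-penta-O-benzyl-(+)-gallocatechin
Conditions: BnBr (5.5 equiv), K2CO3, DMF, Ar, 0 °C → rt
Reagents that add atoms: benzyl bromide, BrCc1ccccc1
Why: Williamson etherification with a carbonate base under argon caps the five phenols and leaves the less acidic C3 alcohol and both stereocentres untouched.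

Step 2
Reactants: 2 5,7,3′,4′,5′-penta-O-benzyl-(+)-gallocatechin
Product: 3 3,5,7,3′,4′,5′-hexa-O-benzyl-(+)-gallocatechin
Conditions: NaH, BnBr, TBAI (cat.), DMF, 0 °C → rt
Reagents that add atoms: benzyl bromide, BrCc1ccccc1
Why: Williamson etherification of the secondary alkoxide caps the last hydroxyl, and with every phenol already etherified no base-induced ring-opening or C2 epimerisation pathway remains.

Step 3
Reactants: 3 3,5,7,3′,4′,5′-hexa-O-benzyl-(+)-gallocatechin
Product: 4 8-bromo-hexa-O-benzylgallocatechin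
Conditions: NBS (1.0 equiv), CH2Cl2, −78 → 0 °C
Reagents that add atoms: N-bromosuccinimide, O=C1CCC(=O)N1Br
Why: Electrophilic aromatic bromination should go to C8, the more accessible of the two free positions of the phloroglucinol-type A ring, which is far more activated than the tribenzyloxyphenyl ring.

Step 4
Reactants: 4 8-bromo-hexa-O-benzylgallocatechin
Product: 5 8-bromo-6-iodo-hexa-O-benzylgallocatechin
Conditions: NIS (1.2 equiv), TFA (10 mol %), CH2Cl2/MeCN, 0 °C → rt, dark
Reagents that add atoms: N-iodosuccinimide, O=C1CCC(=O)N1I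
Why: Electrophilic aromatic iodination at the one remaining A-ring position (C6, two ortho oxygens and one para oxygen) installs a halogen that undergoes metal exchange far faster than the C8 bromine.

Step 5
Reactants: 5 8-bromo-6-iodo-hexa-O-benzylgallocatechin; 6 4-(benzyloxy)-2-hydroxybenzaldehyde
Product: 9 (4-benzyloxy-2-hydroxyphenyl)(8-bromo-hexa-O-benzylgallocatechin-6-yl)methanol as a mixture of carbinol epimers, via arylmagnesium chloride 7 (not isolated), via sodium phenolate 8 (not isolated)
Conditions: 5, i-PrMgCl·LiCl (1.1 equiv), THF, −20 → 0 °C; separately 6 (1.5 equiv), NaH, THF, 0 °C; combine, 0 °C → rt; aq. NH4Cl; Et3N-deactivated silica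
Reagents that add atoms: none
Why: Chemoselective iodine–magnesium exchange leaves the C8 bromine alone and Grignard 1,2-addition to the aldehyde, whose phenol is masked as its sodium salt, gives the diaryl carbinol directly; the carbinol centre forms unselectively and is erased in step 7.

Step 6
Reactants: 10 3,4-bis(benzyloxy)benzaldehyde; 11 bis(pinacolato)borylmethane
Product: 13 (E)-2-[3,4-bis(benzyloxy)styryl]-4,4,5,5-tetramethyl-1,3,2-dioxaborolane, via lithiated diborylmethane 12 (not isolated)
Conditions: LiTMP (from TMPH, n-BuLi), 11, THF, 0 °C; then 10, −78 °C → rt; H2O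
Reagents that add atoms: none
Why: Boron–Wittig olefination, in which the α-boryl carbanion adds to the aldehyde and syn-elimination of the B–O unit delivers the E-alkenylboronate.

Step 7
Reactants: 9 (4-benzyloxy-2-hydroxyphenyl)(8-bromo-hexa-O-benzylgallocatechin-6-yl)methanol; 13 (E)-2-[3,4-bis(benzyloxy)styryl]-4,4,5,5-tetramethyl-1,3,2-dioxaborolane
Product: 15 nona-O-benzyl-8′-bromo-3-deoxy-3β-(pinacolboryl) derivative of the target, via ortho-quinone methide 14 (not isolated)
Conditions: 13 (2.5 equiv), TRIP (10 mol %) of the enantiomeric series that gives the drawn configuration, 5 Å MS, CH2Cl2, −20 °C → rt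
Reagents that add atoms: none
Why: Proposed new method: the phosphoric acid ionises either carbinol epimer to the E ortho-quinone methide 14, the boron-bearing alkene carbon of 13 attacks the methide carbon (future C4) and the methide oxygen closes onto the developing p-alkoxybenzylic C2 cation, an asynchronous inverse-electron-demand oxa-[4+2] cycloaddition. The closest known reaction is the Brønsted- or chiral-phosphoric-acid-catalysed [4+2] of in situ ortho-quinone methides with electron-rich E-styrenes to 2,4-cis-flavans; an alkenyl pinacolboronate as the 2π partner is the untested element. The C ring closes in an intermolecular (4+2) mode, C3–C4 bond first and then six-membered O1–C2 closure of the phenol oxygen onto the benzylic cation. C2/C3 trans follows from suprafacial addition to the E-alkene, C2/C4 cis from the endo placement of the dibenzyloxyphenyl group over the E-methide (its bulky 2,6-dioxygenated aryl sits anti to the carbonyl), and the absolute sense at C4, and with it C2 and C3, from the chiral phosphate bound to the methide oxygen, the remote gallocatechin centres making the two facial outcomes separable diastereomers. Regiochemistry is secured by the 3,4-dibenzyloxyphenyl group, which places the positive charge at C2 while the weakly perturbing Bpin stays on the attacking carbon (an enol ether would reverse it); C8′–Br prevents self-arylation by the D ring, and the robust pinacol ester in a non-nucleophilic medium is chosen so that ring closure outruns loss of boron by alkenyl transfer.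

Step 8
Reactants: 15 nona-O-benzyl-8′-bromo-3-deoxy-3β-(pinacolboryl) derivative of the target
Product: 16 nona-O-benzyl-8′-bromo derivative of the target
Conditions: 30% H2O2, 2 M NaOH, THF, 0 °C → rt
Reagents that add atoms: hydrogen peroxide, OO
Why: Oxidation of the C–B bond by hydroperoxide proceeds by 1,2-migration of carbon from boron to oxygen with retention, so the 3β-boryl group becomes the 3β-hydroxyl (2,3-trans-3,4-trans), as in the hydroboration–oxidation of flav-3-enes.

Step 9
Reactants: 16 nona-O-benzyl-8′-bromo derivative of the target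
Product: 17 target
Conditions: H2 (1 atm), Pd(OH)2/C, Et3N (2 equiv), THF/MeOH/H2O, rt
Reagents that add atoms: none
Why: Palladium-catalysed hydrogenolysis cleaves all nine O-benzyl ethers and hydrodehalogenates C8′–Br in one operation, with triethylamine trapping HBr so that the interflavan bond and all five stereocentres are untouched.

Compound list
1 | (+)-gallocatechin, (2R,3S)-2-(3,4,5-trihydroxyphenyl)chroman-3,5,7-triol | c1c(O)cc2c(c1O)C[C@H](O)[C@@H](c1cc(O)c(O)c(O)c1)O2 | starting material
2 | 5,7,3′,4′,5′-penta-O-benzyl-(+)-gallocatechin (2R,3S; free 3-OH) | c1c(OCc3ccccc3)cc2c(c1OCc3ccccc3)C[C@H](O)[C@@H](c1cc(OCc3ccccc3)c(OCc3ccccc3)c(OCc3ccccc3)c1)O2 | intermediate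
3 | 3,5,7,3′,4′,5′-hexa-O-benzyl-(+)-gallocatechin (2R,3S) | c1c(OCc3ccccc3)cc2c(c1OCc3ccccc3)C[C@H](OCc3ccccc3)[C@@H](c1cc(OCc3ccccc3)c(OCc3ccccc3)c(OCc3ccccc3)c1)O2 | intermediate
4 | 8-bromo-hexa-O-benzylgallocatechin (2R,3S) | c1c(OCc3ccccc3)c(Br)c2c(c1OCc3ccccc3)C[C@H](OCc3ccccc3)[C@@H](c1cc(OCc3ccccc3)c(OCc3ccccc3)c(OCc3ccccc3)c1)O2 | intermediate
5 | 8-bromo-6-iodo-hexa-O-benzylgallocatechin (2R,3S) | Ic1c(OCc3ccccc3)c(Br)c2c(c1OCc3ccccc3)C[C@H](OCc3ccccc3)[C@@H](c1cc(OCc3ccccc3)c(OCc3ccccc3)c(OCc3ccccc3)c1)O2 | intermediate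
6 | 4-(benzyloxy)-2-hydroxybenzaldehyde | O=Cc1ccc(OCc2ccccc2)cc1O | starting material
7 | (8-bromo-hexa-O-benzylgallocatechin-6-yl)magnesium chloride (2R,3S) | Cl[Mg]c1c(OCc3ccccc3)c(Br)c2c(c1OCc3ccccc3)C[C@H](OCc3ccccc3)[C@@H](c1cc(OCc3ccccc3)c(OCc3ccccc3)c(OCc3ccccc3)c1)O2 | intermediate (not isolated)
8 | sodium 5-(benzyloxy)-2-formylphenolate | [Na+].[O-]c1cc(OCc2ccccc2)ccc1C=O | intermediate (not isolated)
9 | (4-benzyloxy-2-hydroxyphenyl)(8-bromo-hexa-O-benzylgallocatechin-6-yl)methanol, both carbinol epimers, lower unit 2R,3S | Oc1cc(OCc3ccccc3)ccc1C(O)c1c(OCc3ccccc3)c(Br)c2c(c1OCc3ccccc3)C[C@H](OCc3ccccc3)[C@@H](c1cc(OCc3ccccc3)c(OCc3ccccc3)c(OCc3ccccc3)c1)O2 | intermediate (key-step precursor)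
10 | 3,4-bis(benzyloxy)benzaldehyde | O=Cc1ccc(OCc2ccccc2)c(OCc2ccccc2)c1 | starting material
11 | bis(pinacolato)borylmethane, 2,2′-methylenebis(4,4,5,5-tetramethyl-1,3,2-dioxaborolane) | CC1(C)OB(CB2OC(C)(C)C(C)(C)O2)OC1(C)C | starting material
12 | lithio-bis(pinacolboryl)methane | [Li]C(B1OC(C)(C)C(C)(C)O1)B1OC(C)(C)C(C)(C)O1 | intermediate (not isolated)
13 | (E)-2-[3,4-bis(benzyloxy)styryl]-4,4,5,5-tetramethyl-1,3,2-dioxaborolane | CC1(C)OB(/C=C/c2ccc(OCc3ccccc3)c(OCc3ccccc3)c2)OC1(C)C | intermediate
14 | (E)-3-(benzyloxy)-6-[(8-bromo-hexa-O-benzylgallocatechin-6-yl)methylidene]cyclohexa-2,4-dien-1-one, the ortho-quinone methide | O=C1C=C(OCc3ccccc3)C=C/C1=C\c1c(OCc3ccccc3)c(Br)c2c(c1OCc3ccccc3)C[C@H](OCc3ccccc3)[C@@H](c1cc(OCc3ccccc3)c(OCc3ccccc3)c(OCc3ccccc3)c1)O2 | intermediate (not isolated)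
15 | nona-O-benzyl-8′-bromo-3-deoxy-3β-(pinacolboryl) derivative of the target; upper unit 2α-aryl, 3β-boryl, 4α-aryl (2S,3S,4S by CIP, boron in place of oxygen), lower unit 2R,3S | O(Cc3ccccc3)c1ccc2c(c1)O[C@H](c1ccc(OCc3ccccc3)c(OCc3ccccc3)c1)[C@@H](B4OC(C)(C)C(C)(C)O4)[C@@H]2c1c(OCc3ccccc3)c(Br)c2c(c1OCc3ccccc3)C[C@H](OCc3ccccc3)[C@@H](c1cc(OCc3ccccc3)c(OCc3ccccc3)c(OCc3ccccc3)c1)O2 | intermediate (key-step product)
16 | nona-O-benzyl-8′-bromo derivative of the target; upper unit 2R,3S,4S with free 3-OH, lower unit 2R,3S | O(Cc3ccccc3)c1ccc2c(c1)O[C@H](c1ccc(OCc3ccccc3)c(OCc3ccccc3)c1)[C@@H](O)[C@@H]2c1c(OCc3ccccc3)c(Br)c2c(c1OCc3ccccc3)C[C@H](OCc3ccccc3)[C@@H](c1cc(OCc3ccccc3)c(OCc3ccccc3)c(OCc3ccccc3)c1)O2 | intermediate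
17 | target; upper unit 2R,3S,4S, lower unit 2R,3S | Oc1ccc2c(c1)O[C@H](c1ccc(O)c(O)c1)[C@@H](O)[C@@H]2c1c(O)cc2c(c1O)C[C@H](O)[C@@H](c1cc(O)c(O)c(O)c1)O2 | target

Total step count: 9. Longest linear sequence: 8 (steps 1–5, 7, 8, 9).

Steps most likely to fail

Step 7. The stabilised methide may be too weak an electrophile for the alkenylboronate, ring closure may lose to deborylative alkenyl transfer, or the catalyst may give poor facial control. The fallback uses known flavan-4-yl cation chemistry, sets out from 4 and rejoins the route at 16. Commercial (2R,3R)-fustin F1 is benzylated at its three phenols (BnBr, K2CO3, DMF) to 7,3′,4′-tri-O-benzylfustin F2. NaBH4 (THF/EtOH, 0 °C) should reduce this to the 2,3-trans-3,4-trans diol (2R,3S,4R)-7,3′,4′-tris(benzyloxy)flavan-3,4-diol F3. Ionisation of F3 at C4 with BF3·OEt2 (CH2Cl2, −40 → 0 °C) in the presence of excess 4 should arylate C6′, since C8′ is blocked, mainly trans to the C3 hydroxyl. This would give 16 directly, and step 9 then finishes the synthesis. C2 and C3 then come from the natural dihydroflavonol and 4α from 1,2-trans attack; any 4β epimer would be removed by chromatography.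

Step 5. The iodine–magnesium exchange may be slow or incomplete, or the di-ortho-substituted arylmagnesium may add sluggishly to the deactivated phenolate-aldehyde and end up protonated on work-up. The fallback sets out from 5 and 6 and rejoins at 9. Aldehyde 6 is silylated (TIPSCl, imidazole, DMF) to 4-(benzyloxy)-2-(triisopropylsilyloxy)benzaldehyde F4, a neutral and much more electrophilic partner. Iodine–lithium exchange on 5 (n-BuLi, THF, −78 °C) gives the 6-lithio derivative of 8-bromo-hexa-O-benzylgallocatechin F5. F5 adds to F4 at −78 °C, with an AcOH quench at that temperature to forestall O→O silyl migration, giving the O-TIPS carbinol F6. Buffered fluoride (TBAF, AcOH, THF, 0 °C) then frees the phenol to give 9.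

Step 4. Iodination may occur on the tribenzyloxyphenyl ring in competition with the crowded C6, or C6 may not react. The fallback sets out from 4, replaces steps 4 and 5, and rejoins at 9. Vilsmeier–Haack formylation (POCl3, DMF, 0 → 60 °C, then aq. NaOAc), a weaker and more site-selective electrophile, should give 8-bromo-6-formyl-hexa-O-benzylgallocatechin F7. Commercial 4-bromoresorcinol F8 is monobenzylated at the hydroxyl para to bromine (BnBr, K2CO3, acetone; the regioisomer is removed by chromatography) to 5-(benzyloxy)-2-bromophenol F9. With n-BuLi (2 equiv, THF, −78 → 0 °C) F9 gives lithium 5-(benzyloxy)-2-lithiophenolate F10. Addition of excess F10 to F7 at −78 °C should give 9 without any phenol protecting group.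

Further compounds
F1 | step 7 | (2R,3R)-fustin (purchased starting material of the fallback) | Oc1ccc2c(c1)O[C@H](c1ccc(O)c(O)c1)[C@@H](O)C2=O
F2 | step 7 | (2R,3R)-7,3′,4′-tri-O-benzylfustin | O(Cc3ccccc3)c1ccc2c(c1)O[C@H](c1ccc(OCc3ccccc3)c(OCc3ccccc3)c1)[C@@H](O)C2=O
F3 | step 7 | (2R,3S,4R)-7,3′,4′-tris(benzyloxy)flavan-3,4-diol | O(Cc3ccccc3)c1ccc2c(c1)O[C@H](c1ccc(OCc3ccccc3)c(OCc3ccccc3)c1)[C@@H](O)[C@@H]2O
F4 | step 5 | 4-(benzyloxy)-2-(triisopropylsilyloxy)benzaldehyde | O=Cc1ccc(OCc2ccccc2)cc1O[Si](C(C)C)(C(C)C)C(C)C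
F5 | step 5 | 6-lithio-8-bromo-hexa-O-benzylgallocatechin (2R,3S) | [Li]c1c(OCc3ccccc3)c(Br)c2c(c1OCc3ccccc3)C[C@H](OCc3ccccc3)[C@@H](c1cc(OCc3ccccc3)c(OCc3ccccc3)c(OCc3ccccc3)c1)O2
F6 | step 5 | [4-benzyloxy-2-(triisopropylsilyloxy)phenyl](8-bromo-hexa-O-benzylgallocatechin-6-yl)methanol, both carbinol epimers | CC(C)[Si](C(C)C)(C(C)C)Oc1cc(OCc3ccccc3)ccc1C(O)c1c(OCc3ccccc3)c(Br)c2c(c1OCc3ccccc3)C[C@H](OCc3ccccc3)[C@@H](c1cc(OCc3ccccc3)c(OCc3ccccc3)c(OCc3ccccc3)c1)O2
F7 | step 4 | 8-bromo-6-formyl-hexa-O-benzylgallocatechin (2R,3S) | O=Cc1c(OCc3ccccc3)c(Br)c2c(c1OCc3ccccc3)C[C@H](OCc3ccccc3)[C@@H](c1cc(OCc3ccccc3)c(OCc3ccccc3)c(OCc3ccccc3)c1)O2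
F8 | step 4 | 4-bromoresorcinol (purchased starting material of the fallback) | Oc1ccc(Br)c(O)c1
F9 | step 4 | 5-(benzyloxy)-2-bromophenol | Oc1cc(OCc2ccccc2)ccc1Br
F10 | step 4 | lithium 5-(benzyloxy)-2-lithiophenolate | [Li]Oc1cc(OCc2ccccc2)ccc1[Li]
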